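**Retrosynthetic overview** (carotenoid numbering: β-ring C1–C6, ε-ring C1'–C6', chain C7–C15 and C15'–C7', chain methyls C19, C20, C19', C20')
- Helenien ⇒ lutein (two ester C–O bonds, made last) ⇒ lutein bis-silyl ether.
- Key disconnection C14–C15: a C18 β-ring trienyne with a terminal C13≡C14 alkyne is methylaluminated and coupled in the same pot with a C21 ε-ring pentaenyl bromide (Br on C15). This one operation brings in C20, sets 13E and completes the C40 nonaene.
- Enabling feature: C13 carries a methyl group and forms the E-trisubstituted C13=C14 alkene, and C14–C15 is an sp2–sp2 single bond next to the E C15=C15' alkene. This is the retron of syn Me–Al addition to a 1-alkyne followed by alkenyl–alkenyl coupling, and it recurs at C9/C10, C9'/C10' and C13'/C14'.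
- Both halves use the same iteration: methyl ketone → 1-en-3-yne → methylalumination/coupling with (E)-BrCH=CH–C≡C–SiMe3. (E)-BrCH=CHI supplies C15/C15'.
- No ring is formed. The β-ring (C3 R) is bought as (4R,6R)-actinol and the ε-ring (C6' R) as (R)-α-ionone; C3' is set by allylic oxidation and CBS reduction.

Key step: step 18

Assumption: (4R,6R)-actinol and (R)-(+)-α-ionone are bought as single enantiomers; all polyenes are handled under argon in dim light.

**Step 1**
Reactants: 1 acetylene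
Product: 2 (E)-1-bromo-2-iodoethene
Conditions: IBr, 48% aq. HBr, 0 °C
Reagents that add atoms: iodine monobromide, BrI
Why: Electrophilic anti-addition of I–Br to the alkyne through an iodonium ion should give the E-dihaloalkene (alkyne halogenation).

**Step 2**
Reactants: 2 (E)-1-bromo-2-iodoethene; 3 ethynyltrimethylsilane
Product: 4 (E)-(4-bromobut-3-en-1-yn-1-yl)trimethylsilane
Conditions: Pd(PPh3)4 (cat.), CuI (cat.), i-Pr2NH, THF, 0 °C to rt
Reagents that add atoms: none
Why: Sonogashira coupling, in which zerovalent palladium inserts into C–I much faster than into C–Br and the alkene geometry is retained, so the E-bromoenyne should form selectively.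

**Step 3**
Reactants: 5 (4R,6R)-4-hydroxy-2,2,6-trimethylcyclohexan-1-one ((4R,6R)-actinol)
Product: 6 (4R,6R)-4-[(tert-butyldimethylsilyl)oxy]-2,2,6-trimethylcyclohexan-1-one
Conditions: TBSCl, imidazole, DMF, rt
Reagents that add atoms: tert-butyldimethylsilyl chloride, CC(C)(C)[Si](C)(C)Cl
Why: Imidazole-promoted silylation of a secondary alcohol; no stereocentre is touched.

**Step 4**
Reactants: 6 silyl ether of actinol
Product: 7 (4R)-4-[(tert-butyldimethylsilyl)oxy]-2,6,6-trimethylcyclohex-1-en-1-yl trifluoromethanesulfonate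
Conditions: LiN(i-Pr)2, THF, −78 to 0 °C; PhNTf2, 0 °C to rt
Reagents that add atoms: N-phenylbis(trifluoromethanesulfonimide), O=S(=O)(N(c1ccccc1)S(=O)(=O)C(F)(F)F)C(F)(F)F
Why: Enolate O-triflation; only C6 carries an α-hydrogen (C2 is quaternary), so a single tetrasubstituted enol triflate should form, the C6 centre being erased on purpose and the remote C4 centre left untouched.

**Step 5**
Reactants: 7 enol triflate; 8 but-3-en-2-one (methyl vinyl ketone)
Product: 9 (3E)-4-[(4R)-4-[(tert-butyldimethylsilyl)oxy]-2,6,6-trimethylcyclohex-1-en-1-yl]but-3-en-2-one ((3R)-3-silyloxy-β-ionone)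
Conditions: Pd(OAc)2 (cat.), PPh3, Et3N, DMF, 70 °C
Reagents that add atoms: none
Why: Mizoroki–Heck vinylation of an enol triflate with an electron-poor alkene; syn insertion and syn β-hydride elimination should give the 7E enone and form C6–C7.

**Step 6**
Reactants: 9 (3R)-3-silyloxy-β-ionone
Product: 11 tert-butyl{[(1R)-4-[(1E)-but-1-en-3-yn-1-yl]-3,5,5-trimethylcyclohex-3-en-1-yl]oxy}dimethylsilane, via enol diethyl phosphate 10 (not isolated)
Conditions: LiN(i-Pr)2 (1 equiv), THF, −78 °C; ClP(O)(OEt)2, −78 °C to rt; LiN(i-Pr)2 (2.3 equiv), −78 °C to rt; aq. NH4Cl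
Reagents that add atoms: none
Why: Kinetic deprotonation of the acetyl methyl group, O-phosphorylation and base-induced elimination of diethyl phosphate (enol phosphate elimination) should turn the methyl ketone into the terminal alkyne without touching the 7E alkene.

**Step 7**
Reactants: 11 β-ring dienyne; 4 (E)-(4-bromobut-3-en-1-yn-1-yl)trimethylsilane
Product: 13 tert-butyl{[(1R)-3,5,5-trimethyl-4-[(1E,3E,5E)-3-methyl-8-(trimethylsilyl)octa-1,3,5-trien-7-yn-1-yl]cyclohex-3-en-1-yl]oxy}dimethylsilane, via dienyl(dimethyl)alane 12 (not isolated)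
Conditions: Me3Al (2 equiv), Cp2ZrCl2 (0.2 equiv), (CH2Cl)2, rt; volatiles removed; 4, ZnCl2 (0.3 equiv), Pd2(dba)3 (cat.), P(2-furyl)3, THF, rt
Reagents that add atoms: trimethylaluminium, C[Al](C)C
Why: Zirconium-catalysed syn methylalumination (Negishi carboalumination) puts the methyl group on C9 and Al on C10 (9E), and Negishi coupling of the alkenylalane with the C–Br bond of 4 goes with retention at both alkenes (11E).

**Step 8**
Reactants: 13 silylated β-ring trienyne
Product: 14 tert-butyl{[(1R)-3,5,5-trimethyl-4-[(1E,3E,5E)-3-methylocta-1,3,5-trien-7-yn-1-yl]cyclohex-3-en-1-yl]oxy}dimethylsilane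
Conditions: K2CO3 (cat.), MeOH/THF, rt
Reagents that add atoms: none
Why: Methoxide-catalysed protodesilylation of the alkynyl C–Si bond; the secondary TBS ether is stable to these conditions.

**Step 9**
Reactants: 15 (3E)-4-[(1R)-2,6,6-trimethylcyclohex-2-en-1-yl]but-3-en-2-one ((R)-α-ionone)
Product: 16 2-methyl-2-{(E)-2-[(1R)-2,6,6-trimethylcyclohex-2-en-1-yl]ethenyl}-1,3-dioxolane
Conditions: Me3SiOCH2CH2OSiMe3, Me3SiOTf (cat.), CH2Cl2, −78 °C; pyridine quench
Reagents that add atoms: 1,2-bis(trimethylsilyloxy)ethane, C[Si](C)(C)OCCO[Si](C)(C)C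
Why: Noyori ketalisation under kinetic, low-temperature conditions should mask C9'=O without moving the C7'=C8' alkene or epimerising C6'.

**Step 10**
Reactants: 16 α-ionone dioxolane
Product: 18 (4R)-3,5,5-trimethyl-4-[(E)-2-(2-methyl-1,3-dioxolan-2-yl)ethenyl]cyclohex-2-en-1-one, via allylic tert-butyl peroxide 17 (not isolated)
Conditions: t-BuOOH (5 equiv), Rh2(cap)4 (cap = caprolactamate, cat.), K2CO3 (0.5 equiv), CH2Cl2, rt
Reagents that add atoms: tert-butyl hydroperoxide, CC(C)(C)OO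
Why: Radical allylic C–H oxidation (Kharasch-type peroxidation, then loss of tert-butanol from 17) should occur at the only unhindered ring allylic methylene, C3', as is usual for α-ionone derivatives, because the doubly allylic C6'–H is shielded by the C1' gem-dimethyl and C5' methyl groups.

**Step 11**
Reactants: 18 3'-oxo ketal
Product: 19 (1R,4R)-3,5,5-trimethyl-4-[(E)-2-(2-methyl-1,3-dioxolan-2-yl)ethenyl]cyclohex-2-en-1-ol
Conditions: (S)-Me-CBS oxazaborolidine (20 mol %), catecholborane, toluene, −78 °C; aq. NaOH work-up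
Reagents that add atoms: none
Why: Corey–Bakshi–Shibata reduction, in which the (S)-catalyst binds the enone with its alkenyl arm as the large group and delivers hydride to the face that gives the 3'R carbinol (reagent control, trans to the C6' chain), with catecholborane favouring 1,2-reduction.

**Step 12**
Reactants: 19 allylic alcohol
Product: 20 tert-butyl{[(1R,4R)-3,5,5-trimethyl-4-[(E)-2-(2-methyl-1,3-dioxolan-2-yl)ethenyl]cyclohex-2-en-1-yl]oxy}dimethylsilane
Conditions: TBSCl, imidazole, DMF, rt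
Reagents that add atoms: tert-butyldimethylsilyl chloride, CC(C)(C)[Si](C)(C)Cl
Why: Imidazole-promoted silylation with retention at C3'.

**Step 13**
Reactants: 20 silyl ether ketal
Product: 21 (3E)-4-[(1R,4R)-4-[(tert-butyldimethylsilyl)oxy]-2,6,6-trimethylcyclohex-2-en-1-yl]but-3-en-2-one ((3R,6R)-3-silyloxy-α-ionone)
Conditions: PPTS (cat.), acetone/H2O, rt
Reagents that add atoms: water, O
Why: Mild acid-catalysed hydrolysis of the allylic dioxolane through a stabilised oxocarbenium ion; the TBS ether and the C6' centre should survive.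

**Step 14**
Reactants: 21 (3R,6R)-3-silyloxy-α-ionone
Product: 23 tert-butyl{[(1R,4R)-4-[(1E)-but-1-en-3-yn-1-yl]-3,5,5-trimethylcyclohex-2-en-1-yl]oxy}dimethylsilane, via enol diethyl phosphate 22 (not isolated)
Conditions: LiN(i-Pr)2 (1 equiv), THF, −78 °C; ClP(O)(OEt)2, −78 °C to rt; LiN(i-Pr)2 (2.3 equiv), −78 °C to rt; aq. NH4Cl
Reagents that add atoms: none
Why: The same enol phosphate elimination as in step 6; at −78 °C kinetic deprotonation should occur at the methyl group and then at the vinylic C–H of 22, not at the hindered C6'–H.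

**Step 15**
Reactants: 23 ε-ring enyne; 4 (E)-(4-bromobut-3-en-1-yn-1-yl)trimethylsilane
Product: 25 tert-butyl{[(1R,4R)-3,5,5-trimethyl-4-[(1E,3E,5E)-3-methyl-8-(trimethylsilyl)octa-1,3,5-trien-7-yn-1-yl]cyclohex-2-en-1-yl]oxy}dimethylsilane, via dienyl(dimethyl)alane 24 (not isolated)
Conditions: Me3Al (2 equiv), Cp2ZrCl2 (0.2 equiv), (CH2Cl)2, rt; volatiles removed; 4, ZnCl2 (0.3 equiv), Pd2(dba)3 (cat.), P(2-furyl)3, THF, rt
Reagents that add atoms: trimethylaluminium, C[Al](C)C
Why: Negishi carboalumination (syn, methyl to C9', 9'E) followed by Negishi coupling with retention (11'E); the isolated ring alkene and the allylic silyl ether should be inert.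

**Step 16**
Reactants: 25 silylated ε-ring trienyne
Product: 26 tert-butyl{[(1R,4R)-3,5,5-trimethyl-4-[(1E,3E,5E)-3-methylocta-1,3,5-trien-7-yn-1-yl]cyclohex-2-en-1-yl]oxy}dimethylsilane
Conditions: K2CO3 (cat.), MeOH/THF, rt
Reagents that add atoms: none
Why: Methoxide-catalysed protodesilylation of the alkynyl C–Si bond only.

**Step 17**
Reactants: 26 ε-ring trienyne; 2 (E)-1-bromo-2-iodoethene
Product: 28 tert-butyl{[(1R,4R)-4-[(1E,3E,5E,7E,9E)-10-bromo-3,7-dimethyldeca-1,3,5,7,9-pentaen-1-yl]-3,5,5-trimethylcyclohex-2-en-1-yl]oxy}dimethylsilane, via trienyl(dimethyl)alane 27 (not isolated)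
Conditions: Me3Al (2 equiv), Cp2ZrCl2 (0.2 equiv), (CH2Cl)2, rt; volatiles removed; 2 (1.5 equiv), ZnCl2 (0.3 equiv), Pd2(dba)3 (cat.), P(2-furyl)3, THF, 0 °C to rt
Reagents that add atoms: trimethylaluminium, C[Al](C)C
Why: Negishi carboalumination sets C20' and 13'E, and the alkenylalane should couple only at the C–I bond of 2 (faster oxidative addition, Negishi coupling), leaving the C15–Br bond for the final union.

**Step 18**
Reactants: 14 β-ring trienyne; 28 ε-ring pentaenyl bromide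
Product: 30 (all-E,3R,3'R,6'R)-3,3'-bis[(tert-butyldimethylsilyl)oxy]-β,ε-carotene (lutein bis-silyl ether), via tetraenyl(dimethyl)alane 29 (not isolated)
Conditions: Me3Al (2 equiv), Cp2ZrCl2 (0.2 equiv), (CH2Cl)2, rt; volatiles removed; 28, ZnCl2 (0.3 equiv), Pd2(dba)3 (cat.), P(2-furyl)3, THF/DMF, rt, dark
Reagents that add atoms: trimethylaluminium, C[Al](C)C
Why: Me3Al and Cp2ZrCl2 form a methylzirconocene–alane pair that adds methyl and metal syn across the terminal C13≡C14 bond of 14 with methyl on the internal carbon, so alane 29 carries the new C20 methyl and a 13E alkene; the alkenyl group then passes from Al through Zn to the alkenylpalladium bromide formed by insertion of zerovalent palladium into C15–Br of 28, and reductive elimination forms C14–C15. The closest known reaction type is the tandem Negishi carboalumination/Pd–Zn cross-coupling used to build all-E polyenes from 1-alkynes and alkenyl halides. No ring is closed and no stereocentre is made; C3, C3' and C6' come unchanged from 14 and 28. The step needs methyl delivery to C13, syn addition (13E) and retention at both coupling carbons (13E, 15E), which are inherent to the mechanism, and chemoselectivity, which should hold because the conjugated C=C bonds and silyl ethers are inert to the Zr/Al reagent and 28 has a single C–Br bond. Room temperature, exclusion of light and removal of excess Me3Al before coupling should limit E/Z scrambling and methyl transfer.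

**Step 19**
Reactants: 30 lutein bis-silyl ether
Product: 31 (all-E,3R,3'R,6'R)-β,ε-carotene-3,3'-diol (lutein)
Conditions: n-Bu4NF, THF, rt, dark
Reagents that add atoms: none
Why: Fluoride-driven cleavage of both Si–O bonds under non-acidic conditions that should spare the acid-labile allylic C3' alcohol and the polyene.

**Step 20**
Reactants: 31 lutein; 32 hexadecanoyl chloride (palmitoyl chloride)
Product: 33 helenien, (all-E,3R,3'R,6'R)-β,ε-carotene-3,3'-diyl dihexadecanoate
Conditions: 32 (3 equiv in all), pyridine, DMAP (cat.), CH2Cl2, 0 °C to rt, dark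
Reagents that add atoms: hexadecanoyl chloride (the second equivalent of 32), CCCCCCCCCCCCCCCC(=O)Cl
Why: DMAP-catalysed O-acylation through the N-acylpyridinium ion should esterify both secondary alcohols, one molecule of acid chloride being consumed per hydroxyl (two in all), with retention at C3 and C3' because no C–O bond of the carotenoid is broken and pyridine buffers the HCl that would otherwise ionise the allylic C3' position.

**Compound list**
1 | acetylene | C#C | starting material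
2 | (E)-1-bromo-2-iodoethene | Br/C=C/I | intermediate
3 | ethynyltrimethylsilane | C#C[Si](C)(C)C | starting material
4 | (E)-(4-bromobut-3-en-1-yn-1-yl)trimethylsilane | C[Si](C)(C)C#C/C=C/Br | intermediate
5 | (4R,6R)-4-hydroxy-2,2,6-trimethylcyclohexan-1-one | C[C@@H]1C[C@@H](O)CC(C)(C)C1=O | starting material
6 | (4R,6R)-4-[(tert-butyldimethylsilyl)oxy]-2,2,6-trimethylcyclohexan-1-one | C[C@@H]1C[C@@H](O[Si](C)(C)C(C)(C)C)CC(C)(C)C1=O | intermediate
7 | (4R)-4-[(tert-butyldimethylsilyl)oxy]-2,6,6-trimethylcyclohex-1-en-1-yl trifluoromethanesulfonate | CC(C)(C)[Si](C)(C)O[C@@H]1CC(C)=C(OS(=O)(=O)C(F)(F)F)C(C)(C)C1 | intermediate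
8 | but-3-en-2-one | CC(=O)C=C | starting material
9 | (3E)-4-[(4R)-4-[(tert-butyldimethylsilyl)oxy]-2,6,6-trimethylcyclohex-1-en-1-yl]but-3-en-2-one | CC(C)(C)[Si](C)(C)O[C@@H]1CC(C)=C(/C=C/C(C)=O)C(C)(C)C1 | intermediate
10 | (3E)-4-[(4R)-4-[(tert-butyldimethylsilyl)oxy]-2,6,6-trimethylcyclohex-1-en-1-yl]buta-1,3-dien-2-yl diethyl phosphate | CC(C)(C)[Si](C)(C)O[C@@H]1CC(C)=C(/C=C/C(=C)OP(=O)(OCC)OCC)C(C)(C)C1 | intermediate
11 | tert-butyl{[(1R)-4-[(1E)-but-1-en-3-yn-1-yl]-3,5,5-trimethylcyclohex-3-en-1-yl]oxy}dimethylsilane | CC(C)(C)[Si](C)(C)O[C@@H]1CC(C)=C(/C=C/C#C)C(C)(C)C1 | intermediate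
12 | dimethyl{(1E,3E)-2-methyl-4-[(4R)-4-(tert-butyldimethylsilyloxy)-2,6,6-trimethylcyclohex-1-en-1-yl]buta-1,3-dien-1-yl}alane | CC(C)(C)[Si](C)(C)O[C@@H]1CC(C)=C(/C=C/C(C)=C/[Al](C)C)C(C)(C)C1 | intermediate
13 | tert-butyl{[(1R)-3,5,5-trimethyl-4-[(1E,3E,5E)-3-methyl-8-(trimethylsilyl)octa-1,3,5-trien-7-yn-1-yl]cyclohex-3-en-1-yl]oxy}dimethylsilane | CC(C)(C)[Si](C)(C)O[C@@H]1CC(C)=C(/C=C/C(C)=C/C=C/C#C[Si](C)(C)C)C(C)(C)C1 | intermediate
14 | tert-butyl{[(1R)-3,5,5-trimethyl-4-[(1E,3E,5E)-3-methylocta-1,3,5-trien-7-yn-1-yl]cyclohex-3-en-1-yl]oxy}dimethylsilane | CC(C)(C)[Si](C)(C)O[C@@H]1CC(C)=C(/C=C/C(C)=C/C=C/C#C)C(C)(C)C1 | intermediate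
15 | (3E)-4-[(1R)-2,6,6-trimethylcyclohex-2-en-1-yl]but-3-en-2-one | CC(=O)/C=C/[C@H]1C(C)=CCCC1(C)C | starting material
16 | 2-methyl-2-{(E)-2-[(1R)-2,6,6-trimethylcyclohex-2-en-1-yl]ethenyl}-1,3-dioxolane | CC1(/C=C/[C@H]2C(C)=CCCC2(C)C)OCCO1 | intermediate
17 | 2-{(E)-2-[(1R)-4-(tert-butylperoxy)-2,6,6-trimethylcyclohex-2-en-1-yl]ethenyl}-2-methyl-1,3-dioxolane (both C4 epimers) | CC1(/C=C/[C@H]2C(C)=CC(OOC(C)(C)C)CC2(C)C)OCCO1 | intermediate
18 | (4R)-3,5,5-trimethyl-4-[(E)-2-(2-methyl-1,3-dioxolan-2-yl)ethenyl]cyclohex-2-en-1-one | CC1(/C=C/[C@H]2C(C)=CC(=O)CC2(C)C)OCCO1 | intermediate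
19 | (1R,4R)-3,5,5-trimethyl-4-[(E)-2-(2-methyl-1,3-dioxolan-2-yl)ethenyl]cyclohex-2-en-1-ol | CC1(/C=C/[C@H]2C(C)=C[C@H](O)CC2(C)C)OCCO1 | intermediate
20 | tert-butyl{[(1R,4R)-3,5,5-trimethyl-4-[(E)-2-(2-methyl-1,3-dioxolan-2-yl)ethenyl]cyclohex-2-en-1-yl]oxy}dimethylsilane | CC1(/C=C/[C@H]2C(C)=C[C@H](O[Si](C)(C)C(C)(C)C)CC2(C)C)OCCO1 | intermediate
21 | (3E)-4-[(1R,4R)-4-[(tert-butyldimethylsilyl)oxy]-2,6,6-trimethylcyclohex-2-en-1-yl]but-3-en-2-one | CC(=O)/C=C/[C@H]1C(C)=C[C@H](O[Si](C)(C)C(C)(C)C)CC1(C)C | intermediate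
22 | (3E)-4-[(1R,4R)-4-[(tert-butyldimethylsilyl)oxy]-2,6,6-trimethylcyclohex-2-en-1-yl]buta-1,3-dien-2-yl diethyl phosphate | C=C(OP(=O)(OCC)OCC)/C=C/[C@H]1C(C)=C[C@H](O[Si](C)(C)C(C)(C)C)CC1(C)C | intermediate
23 | tert-butyl{[(1R,4R)-4-[(1E)-but-1-en-3-yn-1-yl]-3,5,5-trimethylcyclohex-2-en-1-yl]oxy}dimethylsilane | C#C/C=C/[C@H]1C(C)=C[C@H](O[Si](C)(C)C(C)(C)C)CC1(C)C | intermediate
24 | dimethyl{(1E,3E)-2-methyl-4-[(1R,4R)-4-(tert-butyldimethylsilyloxy)-2,6,6-trimethylcyclohex-2-en-1-yl]buta-1,3-dien-1-yl}alane | C[Al](C)/C=C(C)/C=C/[C@H]1C(C)=C[C@H](O[Si](C)(C)C(C)(C)C)CC1(C)C | intermediate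
25 | tert-butyl{[(1R,4R)-3,5,5-trimethyl-4-[(1E,3E,5E)-3-methyl-8-(trimethylsilyl)octa-1,3,5-trien-7-yn-1-yl]cyclohex-2-en-1-yl]oxy}dimethylsilane | C[Si](C)(C)C#C/C=C/C=C(C)/C=C/[C@H]1C(C)=C[C@H](O[Si](C)(C)C(C)(C)C)CC1(C)C | intermediate
26 | tert-butyl{[(1R,4R)-3,5,5-trimethyl-4-[(1E,3E,5E)-3-methylocta-1,3,5-trien-7-yn-1-yl]cyclohex-2-en-1-yl]oxy}dimethylsilane | C#C/C=C/C=C(C)/C=C/[C@H]1C(C)=C[C@H](O[Si](C)(C)C(C)(C)C)CC1(C)C | intermediate
27 | dimethyl{(1E,3E,5E,7E)-2,6-dimethyl-8-[(1R,4R)-4-(tert-butyldimethylsilyloxy)-2,6,6-trimethylcyclohex-2-en-1-yl]octa-1,3,5,7-tetraen-1-yl}alane | C[Al](C)/C=C(C)/C=C/C=C(C)/C=C/[C@H]1C(C)=C[C@H](O[Si](C)(C)C(C)(C)C)CC1(C)C | intermediate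
28 | tert-butyl{[(1R,4R)-4-[(1E,3E,5E,7E,9E)-10-bromo-3,7-dimethyldeca-1,3,5,7,9-pentaen-1-yl]-3,5,5-trimethylcyclohex-2-en-1-yl]oxy}dimethylsilane | Br/C=C/C=C(C)/C=C/C=C(C)/C=C/[C@H]1C(C)=C[C@H](O[Si](C)(C)C(C)(C)C)CC1(C)C | intermediate
29 | dimethyl{(1E,3E,5E,7E)-2,6-dimethyl-8-[(4R)-4-(tert-butyldimethylsilyloxy)-2,6,6-trimethylcyclohex-1-en-1-yl]octa-1,3,5,7-tetraen-1-yl}alane | CC(C)(C)[Si](C)(C)O[C@@H]1CC(C)=C(/C=C/C(C)=C/C=C/C(C)=C/[Al](C)C)C(C)(C)C1 | intermediate
30 | (all-E,3R,3'R,6'R)-3,3'-bis[(tert-butyldimethylsilyl)oxy]-β,ε-carotene | CC(C)(C)[Si](C)(C)O[C@@H]1CC(C)=C(/C=C/C(C)=C/C=C/C(C)=C/C=C/C=C(C)/C=C/C=C(C)/C=C/[C@H]2C(C)=C[C@H](O[Si](C)(C)C(C)(C)C)CC2(C)C)C(C)(C)C1 | intermediate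
31 | (all-E,3R,3'R,6'R)-β,ε-carotene-3,3'-diol (lutein) | O[C@@H]1CC(C)=C(/C=C/C(C)=C/C=C/C(C)=C/C=C/C=C(C)/C=C/C=C(C)/C=C/[C@H]2C(C)=C[C@H](O)CC2(C)C)C(C)(C)C1 | intermediate
32 | hexadecanoyl chloride | CCCCCCCCCCCCCCCC(=O)Cl | starting material
33 | helenien, (all-E,3R,3'R,6'R)-β,ε-carotene-3,3'-diyl dihexadecanoate | CCCCCCCCCCCCCCCC(=O)O[C@@H]1CC(C)=C(/C=C/C(C)=C/C=C/C(C)=C/C=C/C=C(C)/C=C/C=C(C)/C=C/[C@H]2C(C)=C[C@H](OC(=O)CCCCCCCCCCCCCCC)CC2(C)C)C(C)(C)C1 | target

**Step count and risks**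
Total step count: 20. Longest linear sequence: 12 steps (steps 9–20, from (R)-α-ionone).

Steps most likely to fail:

1. Step 18. The one-pot sequence on two sensitive polyenes may suffer from incomplete methylalumination, protodemetalation, homocoupling or E/Z isomerisation of the nonaene. Fallback: separate the metalation from the coupling and change the metal. Setting out from 14, methylalumination followed by iodinolysis (I2, THF, −30 °C) should give the β-ring tetraenyl iodide F1. Setting out from 28, stannylation with (Bu3Sn)2 and Pd(PPh3)4 should give the ε-ring pentaenylstannane F2. Stille coupling of the two (Pd2(dba)3, AsPh3, NMP, rt) forms the same C14–C15 bond and comes back to the route at 30.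

2. Step 11. Facial selectivity may be poor if the catalyst's preference is opposed by the C6' side chain, and conjugate reduction may compete. Fallback: setting out from 18, Luche reduction (NaBH4, CeCl3·7H2O, MeOH, −78 °C) gives 19 together with its C3' epimer, the cis allylic alcohol F3, and the two are separated. Mitsunobu inversion of the cis alcohol (4-nitrobenzoic acid, PPh3, DIAD, THF) should give the 3'R 4-nitrobenzoate F4. Methanolysis (K2CO3, MeOH) comes back to the route at 19.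

3. Step 5. Insertion into the hindered, tetrasubstituted alkenylpalladium may be slow, with polymerisation of the enone or hydrolysis of the triflate taking over. Fallback: setting out from 7, Stille coupling (Pd2(dba)3, AsPh3, LiCl, NMP, 60 °C) with (E)-4-(tributylstannyl)but-3-en-2-one F5 comes back to the route at 9. The stannane is made from commercial (E)-1,2-bis(tributylstannyl)ethene and acetyl chloride with PdCl2(MeCN)2.

**Further compounds**
F1 | step 18 | tert-butyl{[(1R)-4-[(1E,3E,5E,7E)-8-iodo-3,7-dimethylocta-1,3,5,7-tetraen-1-yl]-3,5,5-trimethylcyclohex-3-en-1-yl]oxy}dimethylsilane | CC(C)(C)[Si](C)(C)O[C@@H]1CC(C)=C(/C=C/C(C)=C/C=C/C(C)=C/I)C(C)(C)C1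
F2 | step 18 | tert-butyl{[(1R,4R)-4-[(1E,3E,5E,7E,9E)-3,7-dimethyl-10-(tributylstannyl)deca-1,3,5,7,9-pentaen-1-yl]-3,5,5-trimethylcyclohex-2-en-1-yl]oxy}dimethylsilane | CCCC[Sn](CCCC)(CCCC)/C=C/C=C(C)/C=C/C=C(C)/C=C/[C@H]1C(C)=C[C@H](O[Si](C)(C)C(C)(C)C)CC1(C)C
F3 | step 11 | (1S,4R)-3,5,5-trimethyl-4-[(E)-2-(2-methyl-1,3-dioxolan-2-yl)ethenyl]cyclohex-2-en-1-ol | CC1(/C=C/[C@H]2C(C)=C[C@@H](O)CC2(C)C)OCCO1
F4 | step 11 | (1R,4R)-3,5,5-trimethyl-4-[(E)-2-(2-methyl-1,3-dioxolan-2-yl)ethenyl]cyclohex-2-en-1-yl 4-nitrobenzoate | CC1(/C=C/[C@H]2C(C)=C[C@H](OC(=O)c3ccc(cc3)[N+](=O)[O-])CC2(C)C)OCCO1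
F5 | step 5 | (E)-4-(tributylstannyl)but-3-en-2-one | CCCC[Sn](CCCC)(CCCC)/C=C/C(C)=O
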